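Compound numbers used below are those of the steps and of the compound list that follows them.

## Analysis of the target

Target 20 (C58H68O20) is a linear chain of five six-membered carbocycles joined by four methylene bridges. Rings A and E are 2-butanoyl-4,4-dimethylcyclohexane-1,3,5-trione (butyrylfilicinic acid) units drawn as dienols. Rings B, C and D are butyrylphloroglucinol benzene rings in which every ring carbon is substituted.

There is no stereocentre. The quaternary carbons of rings A and E carry two identical methyl groups, and a mirror plane through ring C maps ring A onto ring E and ring B onto ring D. The only isomerism is keto–enol tautomerism.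

The sensitive groups are nine phenols and four enols, which oxidise in air as their anions, and the β-triketone rings, which hot alkali opens by retro-Claisen cleavage. Most delicate are the four aryl–CH2 bonds: once the rings are free phenols they break and re-form under acid (ipso-protonation) and under base (quinone methide formation), which scrambles the ring order.

The difficulty is therefore sequence. Condensing the monomers with a one-carbon electrophile gives a statistical mixture of oligomers, and ring C must be substituted at all six carbons with two neighbours that differ only by their place in the chain.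

The strategy rests on the two inner bridging carbons. Both are bonded to ring C, at C2 and C4 on either side of one oxygen-bearing carbon, and each is bonded on its other side to an oxygen-flanked carbon of ring B or ring D. These two CH2–aryl bonds can be formed once and irreversibly by sp3–sp2 cross-coupling, with boron on the ring C methylene carbons and bromine on rings B and D, while all nine oxygens are methyl ethers. The outer bridges end on the enol carbon of a trione ring and are left for a conjugate addition at the single free carbon of rings B and D.

## Retrosynthetic reasoning

**Outer bridges, 20 ⇒ 13 + two 17.** The bonds cut are those between each outer bridging CH2 and C5 of ring B and of ring D. Cutting on the aromatic side leaves the one-carbon unit on the trione partner as Mannich base 17, a derivative of a small monomer with exactly one free ring carbon. In the forward direction 17 loses its amine to give the exocyclic enone 18, which is attacked by the only unsubstituted carbon of ring B and then, through tetramer 19, by that of ring D. Ring C of 13 has no free carbon, so capping stops after two events. The fragile dearomatised rings A and E enter last, after every Lewis-acid step.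

**Cap, 17 ⇒ 16 ⇒ 14.** The aminomethyl C–C bond of 17 is removed to give 16. The two C–CH3 bonds at one ring carbon of 16 are then removed to give the commercial ketone 14, with 15 as the monomethyl stage. The forward dimethylation must place both methyl groups on the same carbon, which dearomatises the ring and creates the trione. The butyryl group is already present in 14, so no acylation of a trione is needed.

**Phenols and ketones, 13 ⇒ 12 ⇒ 11.** Nine O–CH3 bonds are restored to give 12, because the rings must be inert ethers during the organometallic and Friedel–Crafts steps. Three aryl–C(O) bonds are then cut to give 11. The butyryl groups are placed after the coupling so that the coupling partners stay simple. Their positions need no control: ring C of 11 has one free carbon, rings B and D have two equivalent ones, and the first acyl group deactivates its ring. Acylating before the ethers are cleaved also makes every ring less prone to ipso-protonation when the phenols are unveiled.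

**Key disconnection, 11 ⇒ 8 + two 9.** The two bonds cut run from the inner bridging CH2 groups to rings B and D. Both benzylic nucleophiles are put on ring C and only a halogen on the outer rings. Thus 9 is commercial and monofunctional, only one kind of bond can form, and a failed coupling gives a ring C by-product rather than a sequence isomer. The forward reaction must insert zerovalent palladium into a hindered, electron-rich C–Br bond and transfer a primary benzylic boronate faster than it is protonated, passing through 10.

**Ring C piece, 8 ⇒ 4 ⇒ 3 ⇒ 1 and 5.** The two C–B bonds are traced back to aldehyde carbons through bis(tosylhydrazone) 4, the diazo stage 6 and the geminal tetraboronate 7, with boron supplied by 5. A benzylic halide was avoided as the boron precursor: each CH2 of ring C has two ortho oxygens and one para oxygen and would ionise, and the ring still has a nucleophilic free carbon. The diazo route never passes through a benzylic cation. The two formyl carbons of 3 come from twofold electrophilic formylation of commercial 1 by way of 2.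

## Alternatives that were turned down

**Alternative 1: both terminal trione rings by a double Dieckmann closure.**
- Disconnection: in rings A and E, the bond between the ring carbonyl next to the bridge-bearing carbon and the carbon that later carries the butyryl group.
- Forward key step: the precursor A2 is the core of 13 with an open arm CH2–CH(CO2Me)–CO–CMe2–CO–CH3 on ring B and on ring D. An alkoxide base converts each terminal methyl ketone into its enolate, which attacks the neighbouring ester and closes both six-membered rings to give A1.
- For it: the gem-dimethyl carbon comes from an acyclic building block, so there is no statistical C-methylation of a phloroglucinol. The outer bridges would be made by irreversible enolate alkylation and not by reversible quinone methide chemistry. On both points it is stronger than the chosen route.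
- Against it: the CO–CMe2–CO unit of A2 cannot enolise between its carbonyls, so alkoxide can cleave it by retro-Claisen attack in competition with ring closure. The nine phenols of A2 consume base first, and the closure must then run on a polyanion. A1 lacks both terminal butyryl groups, which means two late C-acylations of cyclic triones in the presence of nine phenols. A2 still needs the ring B–ring C–ring D core, so the inner bridges are left unsolved.
- Comparison: the chosen strategy obtains rings A and E with the butyryl group in place in two steps from 14 and attaches both in one operation. It spends its effort on the bonds that define the sequence.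

**Alternative 2: rings B and D by a double Danheiser benzannulation.**
- Disconnection: two ring bonds in each of rings B and D.
- Forward key step: the ring C bis(siloxyalkyne) A4 is heated with two equivalents of cyclobutenone A5. Each cyclobutenone opens to a vinylketene, adds to an alkyne in a [2+2] sense, opens again and closes by 6π electrocyclisation to a phenol, giving A3.
- For it: every substituent of rings B and D is placed by the annulation. The three oxygens of each new ring are differentiated (free OH, ethyl ether, silyl ether), and the carbon of the outer bridge is already in place as a methoxymethyl handle. On differentiation and on the pre-installed outer bridge carbon it is stronger than the chosen route.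
- Against it: A4 requires two ynolate-type homologations on a ring C diester, and A5 is itself a multistep reagent. The thermal cascade must succeed twice on one molecule. A3 still lacks all three butyryl groups, and Friedel–Crafts acylation would have to tolerate benzylic methyl ethers ortho and para to oxygen, which ionise under Lewis acids. Three kinds of O-protecting group must then be removed.
- Comparison: the differentiation is of no use in 20, because every oxygen of rings B and D ends as a free hydroxyl. The chosen route takes rings B and D from commercial 9 and forms only the two bonds that matter, at a fraction of the step count.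

**Alternative 3: terminal rings from dimethylketene and bis(silyloxy)dienes.**
- Disconnection: in rings A and E, the bond from the bridge-bearing carbon to a ring carbonyl and the bond from the gem-dimethyl carbon to the next carbonyl carbon.
- Forward key step: precursor A7 is the permethylated ring B–ring C–ring D core with an arm CH2–CH=C(OSiMe3)–CH=C(OMe)OSiMe3 on each outer ring. It would combine with dimethylketene A8 in a [4+2] sense across the ketene C=C bond, and acid work-up would give the acyl-free trione rings of A6.
- For it: the gem-dimethyl carbon and one carbonyl arrive as a unit, so there is no C-methylation problem. The nine methyl ethers are still in place during ring construction, which keeps the inner bridges inert. On that point it equals the chosen route, since A7 is built on the same core as 11.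
- Against it: ketenes normally add to dienes in the [2+2] mode or simply C-acylate an electron-rich silyloxydiene at its terminus. The required all-carbon [4+2] mode is the least typical and its periselectivity is not secured by anything in A7. A8 dimerises readily. A7 needs a five-carbon β-keto ester arm on each outer ring, several steps beyond 11. A6 lacks all five butyryl groups, so five acylations of two different kinds and a ninefold ether cleavage would follow.
- Comparison: the chosen route reaches the target in three steps from 11, with the acyl groups of rings A and E brought in ready-made.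

Key step: step 4

Remark on the chemistry: rings A and E of 20 are written as one dienol tautomer of a rapidly equilibrating set, and the target has no stereogenic element, so no step has to control configuration.

## Route

**Step 1**
Reactants: 1 1,3,5-trimethoxybenzene
Product: 3 2,4,6-trimethoxybenzene-1,3-dicarbaldehyde, via 2,4,6-trimethoxybenzaldehyde 2 (not isolated)
Conditions: Cl2CHOMe (5 equiv), TiCl4 (5 equiv), CH2Cl2, −10 °C → rt; then ice, 1 M HCl
Reagents that add atoms: dichloromethyl methyl ether, COC(Cl)Cl; water, O
Why: Rieche formylation; the first formyl group enters quickly to give 2, and the two remaining ring carbons are still activated by two ortho and one para methoxy groups, so excess reagent should drive a second substitution. The doubly formylated ring is much less reactive, which should hold the reaction at the dialdehyde.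

**Step 2**
Reactants: 3 2,4,6-trimethoxybenzene-1,3-dicarbaldehyde
Product: 4 2,4,6-trimethoxybenzene-1,3-dicarbaldehyde bis(4-methylbenzenesulfonylhydrazone), both C=N bonds E
Conditions: TsNHNH2 (2.2 equiv), AcOH (cat.), MeOH, 65 °C; crystallisation on cooling
Reagents that add atoms: 4-methylbenzenesulfonohydrazide, Cc1ccc(cc1)S(=O)(=O)NN
Why: Acid-catalysed condensation of the aldehydes with a sulfonyl hydrazide; aldehyde hydrazones form as the E isomers, and the geometry is lost in the next step.

**Step 3**
Reactants: 4 2,4,6-trimethoxybenzene-1,3-dicarbaldehyde bis(4-methylbenzenesulfonylhydrazone); 5 bis(pinacolato)diboron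
Product: 8 1,3,5-trimethoxy-2,4-bis[(4,4,5,5-tetramethyl-1,3,2-dioxaborolan-2-yl)methyl]benzene, via bis(diazomethyl)arene 6 (not isolated), via tetraboronate 7 (not isolated)
Conditions: NaH (3.0 equiv), 5 (2.6 equiv), PhMe, 110 °C; then MeOH, 60 °C
Reagents that add atoms: none
Why: Transition-metal-free reductive borylation of N-tosylhydrazones: Bamford–Stevens fragmentation of the sodium salts gives the nucleophilic diazo carbons of 6, which add to boron of 5 and, with loss of N2 and a 1,2-boryl shift, give the geminal boronates of 7. Methoxide formed from the excess hydride and methanol then removes one boron of each pair through the α-boryl carbanion, leaving one Bpin group on each benzylic carbon. No benzylic cation is formed, so the electron-rich ring cannot alkylate itself.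

**Step 4**
Reactants: 8 1,3,5-trimethoxy-2,4-bis[(4,4,5,5-tetramethyl-1,3,2-dioxaborolan-2-yl)methyl]benzene; 9 2-bromo-1,3,5-trimethoxybenzene (2.4 equiv)
Product: 11 1,3,5-trimethoxy-2,4-bis(2,4,6-trimethoxybenzyl)benzene, via monocoupled boronate 10 (not isolated)
Conditions: Pd(OAc)2 (5 mol %), SPhos (2-dicyclohexylphosphino-2',6'-dimethoxybiphenyl, 10 mol %), K3PO4 (6 equiv), degassed PhMe/H2O (10:1), 90 °C, Ar
Reagents that add atoms: none
Why: Suzuki–Miyaura cross-coupling of a primary benzylic boronic ester with an aryl bromide is the known reaction type. Pd(OAc)2 is reduced in the flask to zerovalent palladium, whose monophosphine complex with the bulky, electron-rich SPhos should insert into the C–Br bond of 9 although that bond lies between two methoxy groups on an electron-rich ring; a triarylphosphine catalyst is not expected to do this at a useful rate. Phosphate and water activate a Bpin group of 8 as the boronate, the benzylic carbon passes to divalent palladium, and reductive elimination forms the aryl–CH2 bond of 10; the benzylic carbon has no sp3 β-hydrogen, so β-hydride elimination cannot intervene. The second Bpin group of 10 reacts in the same way to give 11. No ring is closed and no stereocentre is formed. The selectivity needed is cross-coupling over protodeboronation and oxidative homocoupling of the benzylic boronate, and it is served by exclusion of oxygen, by the excess of 9, by fast oxidative addition that keeps an arylpalladium species ready for the boronate, and by the electron-rich ring of 8, which disfavours the benzylic carbanion that protodeboronation requires. Regiochemistry and the order ring B–ring C–ring D are fixed by the positions of boron and bromine alone, because 8 carries both benzylic carbons and no halogen while 9 carries one halogen and no boron. The medium is basic and all nine oxygens are methyl ethers, so the acid-promoted exchange of the new diarylmethane bonds has no pathway.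

**Step 5**
Reactants: 11 1,3,5-trimethoxy-2,4-bis(2,4,6-trimethoxybenzyl)benzene
Product: 12 1-[3,5-bis(3-butanoyl-2,4,6-trimethoxybenzyl)-2,4,6-trimethoxyphenyl]butan-1-one
Conditions: butanoyl chloride (3.3 equiv), SnCl4 (3.6 equiv), CH2Cl2, −20 → 0 °C; then cold 1 M HCl
Reagents that add atoms: butanoyl chloride, CCCC(Cl)=O
Why: Friedel–Crafts acylation; ring C has one unsubstituted carbon and rings B and D have two equivalent ones, each flanked by two methoxy groups. The first acyl group deactivates an outer ring, so the third equivalent should go to ring C and not to a second carbon of ring B or ring D. A mild Lewis acid at low temperature is chosen to spare the diarylmethane bonds and the ethers.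

**Step 6**
Reactants: 12 1-[3,5-bis(3-butanoyl-2,4,6-trimethoxybenzyl)-2,4,6-trimethoxyphenyl]butan-1-one
Product: 13 1-[3,5-bis(3-butanoyl-2,4,6-trihydroxybenzyl)-2,4,6-trihydroxyphenyl]butan-1-one
Conditions: BBr3 (15 equiv), CH2Cl2, −78 °C → rt; then ice-water; all handling under Ar
Reagents that add atoms: none
Why: Lewis-acid cleavage of aryl methyl ethers (bromide attacks the methyl group of each O–B adduct); the six ethers ortho to a ketone should go first through chelation, and the three para ethers follow with the excess reagent. Each ring carries an acyl group, which lowers its tendency to ipso-protonation, so the bridges are expected to survive.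

**Step 7**
Reactants: 14 1-(2,4,6-trihydroxyphenyl)butan-1-one
Product: 16 2-butanoyl-3,5-dihydroxy-4,4-dimethylcyclohexa-2,5-dien-1-one (butyrylfilicinic acid), via C-methyl ketone 15 (not isolated)
Conditions: NaOMe (3.5 equiv), MeI (2.5 equiv), MeOH, 0 °C → rt; then 1 M HCl; extraction of 16 into aq. NaHCO3 and re-acidification
Reagents that add atoms: iodomethane, CI
Why: Dearomative gem-dimethylation of an acylphloroglucinol; the polyanion is alkylated at a ring carbon to give 15, whose methyl-bearing carbon is then the most electron-rich site and should take the second methyl group, breaking aromaticity. The product is a vinylogous acid and is separated from the less acidic C-methylated by-products by bicarbonate extraction.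

**Step 8**
Reactants: 16 2-butanoyl-3,5-dihydroxy-4,4-dimethylcyclohexa-2,5-dien-1-one
Product: 17 2-butanoyl-6-[(dimethylamino)methyl]-3,5-dihydroxy-4,4-dimethylcyclohexa-2,5-dien-1-one
Conditions: Me2N+=CH2 I− (Eschenmoser's salt, 1.05 equiv), CH2Cl2, 0 °C → rt; then aq. NaHCO3, 0 °C; zwitterion collected cold
Reagents that add atoms: N,N-dimethylmethyleneiminium iodide, C=[N+](C)C.[I-]
Why: Mannich reaction with a preformed iminium salt at the enol carbon C6, the only unsubstituted ring carbon of 16. With no free formaldehyde and no base in the flask, formation of the methylene-bridged dimer of 16 should be suppressed.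

**Step 9**
Reactants: 13 1-[3,5-bis(3-butanoyl-2,4,6-trihydroxybenzyl)-2,4,6-trihydroxyphenyl]butan-1-one; 17 2-butanoyl-6-[(dimethylamino)methyl]-3,5-dihydroxy-4,4-dimethylcyclohexa-2,5-dien-1-one (2.4 equiv, in portions)
Product: 20 1-[3,5-bis({3-butanoyl-5-[(5-butanoyl-2,4-dihydroxy-3,3-dimethyl-6-oxocyclohexa-1,4-dien-1-yl)methyl]-2,4,6-trihydroxyphenyl}methyl)-2,4,6-trihydroxyphenyl]butan-1-one (CNP0188003.0), via methylidene trione 18 (not isolated), via tetramer 19 (not isolated)
Conditions: 1,4-dioxane, 50 °C, Ar; then 1 M HCl, extraction, chromatography on acid-washed silica
Reagents that add atoms: none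
Why: Mannich-base coupling of an acylfilicinic acid with an acylphloroglucinol: zwitterionic 17 loses dimethylamine by E1cB elimination to give the doubly activated exocyclic enone 18. Conjugate addition of C5 of ring B of 13, which is ortho or para to three hydroxyl groups, gives 19 after re-aromatisation, and the same event on ring D gives 20. Ring C has no free carbon, so exactly two caps can enter.

## Compound list

1 | 1,3,5-trimethoxybenzene | COc1cc(OC)cc(OC)c1 | starting material
2 | 2,4,6-trimethoxybenzaldehyde | COc1cc(OC)c(C=O)c(OC)c1 | intermediate (not isolated)
3 | 2,4,6-trimethoxybenzene-1,3-dicarbaldehyde | COc1cc(OC)c(C=O)c(OC)c1C=O | intermediate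
4 | 2,4,6-trimethoxybenzene-1,3-dicarbaldehyde bis(4-methylbenzenesulfonylhydrazone), both C=N E | COc1cc(OC)c(/C=N/NS(=O)(=O)c2ccc(C)cc2)c(OC)c1/C=N/NS(=O)(=O)c1ccc(C)cc1 | intermediate
5 | bis(pinacolato)diboron | CC1(C)OB(OC1(C)C)B1OC(C)(C)C(C)(C)O1 | starting material
6 | 2,4-bis(diazomethyl)-1,3,5-trimethoxybenzene | COc1cc(OC)c(C=[N+]=[N-])c(OC)c1C=[N+]=[N-] | intermediate (not isolated)
7 | 2,4-bis[bis(4,4,5,5-tetramethyl-1,3,2-dioxaborolan-2-yl)methyl]-1,3,5-trimethoxybenzene | COc1cc(OC)c(C(B2OC(C)(C)C(C)(C)O2)B2OC(C)(C)C(C)(C)O2)c(OC)c1C(B1OC(C)(C)C(C)(C)O1)B1OC(C)(C)C(C)(C)O1 | intermediate (not isolated)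
8 | 1,3,5-trimethoxy-2,4-bis[(4,4,5,5-tetramethyl-1,3,2-dioxaborolan-2-yl)methyl]benzene | COc1cc(OC)c(CB2OC(C)(C)C(C)(C)O2)c(OC)c1CB1OC(C)(C)C(C)(C)O1 | intermediate
9 | 2-bromo-1,3,5-trimethoxybenzene | COc1cc(OC)c(Br)c(OC)c1 | starting material
10 | 2-{[2,4,6-trimethoxy-3-(2,4,6-trimethoxybenzyl)phenyl]methyl}-4,4,5,5-tetramethyl-1,3,2-dioxaborolane | COc1cc(OC)c(Cc2c(OC)cc(OC)cc2OC)c(OC)c1CB1OC(C)(C)C(C)(C)O1 | intermediate (not isolated)
11 | 1,3,5-trimethoxy-2,4-bis(2,4,6-trimethoxybenzyl)benzene | COc1cc(OC)c(Cc2c(OC)cc(OC)cc2OC)c(OC)c1Cc1c(OC)cc(OC)cc1OC | intermediate
12 | 1-[3,5-bis(3-butanoyl-2,4,6-trimethoxybenzyl)-2,4,6-trimethoxyphenyl]butan-1-one | CCCC(=O)c1c(OC)c(Cc2c(OC)cc(OC)c(C(=O)CCC)c2OC)c(OC)c(Cc2c(OC)cc(OC)c(C(=O)CCC)c2OC)c1OC | intermediate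
13 | 1-[3,5-bis(3-butanoyl-2,4,6-trihydroxybenzyl)-2,4,6-trihydroxyphenyl]butan-1-one | CCCC(=O)c1c(O)c(Cc2c(O)cc(O)c(C(=O)CCC)c2O)c(O)c(Cc2c(O)cc(O)c(C(=O)CCC)c2O)c1O | intermediate
14 | 1-(2,4,6-trihydroxyphenyl)butan-1-one | CCCC(=O)c1c(O)cc(O)cc1O | starting material
15 | 1-(2,4,6-trihydroxy-3-methylphenyl)butan-1-one | CCCC(=O)c1c(O)cc(O)c(C)c1O | intermediate (not isolated)
16 | 2-butanoyl-3,5-dihydroxy-4,4-dimethylcyclohexa-2,5-dien-1-one (butyrylfilicinic acid) | CCCC(=O)C1=C(O)C(C)(C)C(O)=CC1=O | intermediate
17 | 2-butanoyl-6-[(dimethylamino)methyl]-3,5-dihydroxy-4,4-dimethylcyclohexa-2,5-dien-1-one | CCCC(=O)C1=C(O)C(C)(C)C(O)=C(CN(C)C)C1=O | intermediate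
18 | 2-butanoyl-3-hydroxy-4,4-dimethyl-6-methylidenecyclohex-2-ene-1,5-dione | CCCC(=O)C1=C(O)C(C)(C)C(=O)C(=C)C1=O | intermediate (not isolated)
19 | tetramer: 13 carrying one (5-butanoyl-2,4-dihydroxy-3,3-dimethyl-6-oxocyclohexa-1,4-dien-1-yl)methyl group at C5 of ring B | CCCC(=O)C1=C(O)C(C)(C)C(O)=C(Cc2c(O)c(Cc3c(O)c(Cc4c(O)cc(O)c(C(=O)CCC)c4O)c(O)c(C(=O)CCC)c3O)c(O)c(C(=O)CCC)c2O)C1=O | intermediate (not isolated)
20 | 1-[3,5-bis({3-butanoyl-5-[(5-butanoyl-2,4-dihydroxy-3,3-dimethyl-6-oxocyclohexa-1,4-dien-1-yl)methyl]-2,4,6-trihydroxyphenyl}methyl)-2,4,6-trihydroxyphenyl]butan-1-one (CNP0188003.0) | CCCC(=O)C1=C(O)C(C)(C)C(O)=C(Cc2c(O)c(Cc3c(O)c(Cc4c(O)c(CC5=C(O)C(C)(C)C(O)=C(C(=O)CCC)C5=O)c(O)c(C(=O)CCC)c4O)c(O)c(C(=O)CCC)c3O)c(O)c(C(=O)CCC)c2O)C1=O | target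

## Step count and risk

Total step count: 9. Longest linear sequence: 7 steps (steps 1, 2, 3, 4, 5, 6 and 9, from 1 to 20); steps 7 and 8 form the two-step side branch from 14 to 17.

**Step 4 (key step).** Both partners are flanked by two ortho methoxy groups, so oxidative addition and transmetalation may be slow enough for protodeboronation of the benzylic boronate, or stalling at the monocoupled stage, to take over. Fallback: the same two bonds are formed by a polar route that sets out from 3. Reduction with NaBH4 in MeOH/THF should give (2,4,6-trimethoxy-1,3-phenylene)dimethanol F2. Its benzylic alcohols ionise under catalytic Sc(OTf)3 in MeNO2 at low temperature, and the cations are trapped by a large excess of 1 in a double Friedel–Crafts benzylation. The fallback returns to the route at 11. It depends on kinetic control and a short reaction time, because the same acid can exchange the new bridges, which is why it is not the first choice.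

**Step 9.** The Mannich and enone chemistry is reversible in the presence of the liberated amine. The one-carbon unit may be handed from ring to ring, 18 may condense with its own precursor, and the second capping may remain incomplete. Fallback: the roles are exchanged. Setting out from 13, aminomethylation of C5 of rings B and D with Eschenmoser's salt gives 1-[3,5-bis({3-butanoyl-5-[(dimethylamino)methyl]-2,4,6-trihydroxyphenyl}methyl)-2,4,6-trihydroxyphenyl]butan-1-one F6. Heating F6 with a large excess of the cheap nucleophile 16 in dioxane returns to the route at 20.

**Step 6.** The Lewis acid may fragment the inner diarylmethane bonds once the first phenols are free, and the three ethers para to the ketones may be cleaved only partly. Fallback: a staged cleavage that sets out from 12. BCl3 in CH2Cl2 at −20 → 0 °C removes only the six chelated ethers ortho to the carbonyl groups, giving 1-[3,5-bis(3-butanoyl-2,4-dihydroxy-6-methoxybenzyl)-2,6-dihydroxy-4-methoxyphenyl]butan-1-one F5. The three remaining ethers, each para to a ketone, are then cleaved without acid by SN2 attack of NaSEt in DMF at 120 °C. Acidification returns to the route at 13.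

**Step 5.** The three acyl groups may be distributed unevenly: the free carbon of ring C is buttressed by two methoxy groups, so a second acylation of an outer ring may compete. Ipso-attack with loss of a trimethoxybenzyl cation is also possible. Fallback: the outer butyryl groups are installed before the coupling. Setting out from 9, acylation with butanoyl chloride and SnCl4 gives 1-(3-bromo-2,4,6-trimethoxyphenyl)butan-1-one F3. Coupling of F3 with 8 under the conditions of step 4 gives 1,3,5-trimethoxy-2,4-bis(3-butanoyl-2,4,6-trimethoxybenzyl)benzene F4. Only ring C of F4 is still electron-rich, so a single acylation returns to the route at 12.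

**Step 3.** The electron-rich diazo intermediate may decompose by azine formation or by carbene insertion into an ortho methoxy C–H bond before it is borylated, and deborylation may run on to the methyl compound. Fallback: the C–B bonds are made by cross-coupling instead. Setting out from 1, dibromination with NBS (2.05 equiv, MeCN, 0 °C) gives 2,4-dibromo-1,3,5-trimethoxybenzene F1. Chemoselective Suzuki coupling of F1 with commercial bis(pinacolboryl)methane (Pd[P(t-Bu)3]2, aq. KOH, dioxane) transfers one CH2Bpin unit to each carbon and returns to the route at 8.

## Further compounds

F1 | step 3 | 2,4-dibromo-1,3,5-trimethoxybenzene | COc1cc(OC)c(Br)c(OC)c1Br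
F2 | step 4 | (2,4,6-trimethoxy-1,3-phenylene)dimethanol | COc1cc(OC)c(CO)c(OC)c1CO
F3 | step 5 | 1-(3-bromo-2,4,6-trimethoxyphenyl)butan-1-one | CCCC(=O)c1c(OC)cc(OC)c(Br)c1OC
F4 | step 5 | 1,3,5-trimethoxy-2,4-bis(3-butanoyl-2,4,6-trimethoxybenzyl)benzene | CCCC(=O)c1c(OC)cc(OC)c(Cc2c(OC)cc(OC)c(Cc3c(OC)cc(OC)c(C(=O)CCC)c3OC)c2OC)c1OC
F5 | step 6 | 1-[3,5-bis(3-butanoyl-2,4-dihydroxy-6-methoxybenzyl)-2,6-dihydroxy-4-methoxyphenyl]butan-1-one | CCCC(=O)c1c(O)c(Cc2c(OC)cc(O)c(C(=O)CCC)c2O)c(OC)c(Cc2c(OC)cc(O)c(C(=O)CCC)c2O)c1O
F6 | step 9 | 1-[3,5-bis({3-butanoyl-5-[(dimethylamino)methyl]-2,4,6-trihydroxyphenyl}methyl)-2,4,6-trihydroxyphenyl]butan-1-one | CCCC(=O)c1c(O)c(Cc2c(O)c(CN(C)C)c(O)c(C(=O)CCC)c2O)c(O)c(Cc2c(O)c(CN(C)C)c(O)c(C(=O)CCC)c2O)c1O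
A1 | alternative 1 | pentamer lacking the two terminal butyryl groups (product of the double Dieckmann closure) | O=C1C=C(O)C(C)(C)C(O)=C1Cc1c(O)c(Cc2c(O)c(Cc3c(O)c(CC4=C(O)C(C)(C)C(O)=CC4=O)c(O)c(C(=O)CCC)c3O)c(O)c(C(=O)CCC)c2O)c(O)c(C(=O)CCC)c1O
A2 | alternative 1 | 13 carrying a 2-(methoxycarbonyl)-4,4-dimethyl-3,5-dioxohexyl arm at C5 of ring B and of ring D (mixture of diastereomers at the two ester-bearing carbons, both lost on ring closure) | CCCC(=O)c1c(O)c(Cc2c(O)c(CC(C(=O)OC)C(=O)C(C)(C)C(C)=O)c(O)c(C(=O)CCC)c2O)c(O)c(Cc2c(O)c(CC(C(=O)OC)C(=O)C(C)(C)C(C)=O)c(O)c(C(=O)CCC)c2O)c1O
A3 | alternative 2 | protected ring B–ring C–ring D trimer with methoxymethyl handles on rings B and D (product of the double benzannulation) | COc1cc(OC)c(Cc2c(O)cc(OCC)c(COC)c2O[Si](C(C)C)(C(C)C)C(C)C)c(OC)c1Cc1c(O)cc(OCC)c(COC)c1O[Si](C(C)C)(C(C)C)C(C)C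
A4 | alternative 2 | 1,3,5-trimethoxy-2,4-bis[3-(triisopropylsilyloxy)prop-2-yn-1-yl]benzene | COc1cc(OC)c(CC#CO[Si](C(C)C)(C(C)C)C(C)C)c(OC)c1CC#CO[Si](C(C)C)(C(C)C)C(C)C
A5 | alternative 2 | 3-ethoxy-2-(methoxymethyl)cyclobut-2-en-1-one | CCOC1=C(COC)C(=O)C1
A6 | alternative 3 | nonamethoxy pentamer with acyl-free terminal trione rings (product of the ketene–diene ring formation) | COc1cc(OC)c(Cc2c(OC)cc(OC)c(CC3=C(O)C(C)(C)C(O)=CC3=O)c2OC)c(OC)c1Cc1c(OC)cc(OC)c(CC2=C(O)C(C)(C)C(O)=CC2=O)c1OC
A7 | alternative 3 | nonamethoxy trimer carrying a 5-methoxy-3,5-bis(trimethylsilyloxy)penta-2,4-dien-1-yl arm on ring B and on ring D (double-bond geometry not fixed) | COc1cc(OC)c(Cc2c(OC)cc(OC)c(CC=C(O[Si](C)(C)C)C=C(OC)O[Si](C)(C)C)c2OC)c(OC)c1Cc1c(OC)cc(OC)c(CC=C(O[Si](C)(C)C)C=C(OC)O[Si](C)(C)C)c1OC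
A8 | alternative 3 | dimethylketene | CC(C)=C=O
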